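**Retrosynthetic overview**

1. Numbering (naphthalene style, kept for every intermediate): ring A = C1–C2–C3=C4–C4a–C8a, ring B = C4a–C5–C6–C7–C8–C8a; C1 carries the dienoic acid, C2 the (E)-but-2-en-2-yl group, C3 a methyl, C7 the sulfate, C8 a methyl.
2. Feature: with C7 at the ketone level, C7(=O)–C6–C5–C4a–C4=C3 is a δ,ε-unsaturated ketone spanning both rings, the retron of an oxy-Cope shift. Rejoining C3 to C7 and cutting C4a–C5 gives a 2-vinylbicyclo[2.2.2]oct-5-en-2-ol with bridgeheads C3 and C8a.
3. Late disconnections: O-sulfate; C1 dienoate (Horner–Wadsworth–Emmons on a C1 aldehyde); C7 alcohol (hydride reduction); C8 methyl (convex-face alkylation of the C5=C6 enone made from the rearrangement enolate).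
4. The bicycle comes from vinyl addition to a C7 ketone, itself the endo Diels–Alder adduct of 6,6-dimethoxy-2-methylcyclohexa-2,4-dienone (from 2-methoxy-6-methylphenol) with a (2Z,4E)-dienyl silyl ether (from tiglic aldehyde); the racemate is resolved.
5. Ring order: the bicyclo[2.2.2]octene (future ring A plus the temporary C3–C7 bond) is built first by cycloaddition; ring B closes in the rearrangement as ring A is released.

Key step: step 8

Remark 1: the target is drawn as the free hydrogen sulfate and free carboxylic acid, so the last step ends with full protonation in the cold.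
Remark 2: the Diels–Alder step gives a racemate; the wanted antipode is separated on a chiral phase and assigned by vibrational circular dichroism against the computed spectrum. Racemates are written as the dot-joined pair of enantiomers.
Remark 3: the rearrangement enolate is silylated in the flask and the free C7 ketone is never liberated, because only the enolate holds the C6=C7 regiochemistry that the next step needs.

**Route**

Step 1
Reactants: 1 tiglic aldehyde; 2 methyl bis(2,2,2-trifluoroethyl)phosphonoacetate
Product: 3 methyl (2Z,4E)-4-methylhexa-2,4-dienoate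
Conditions: KN(SiMe3)2, 18-crown-6, THF, −78 °C
Reagents that add atoms: none
Why: Still–Gennari olefination, in which the electron-poor phosphonate anion with a dissociated potassium counter-ion eliminates from the kinetically formed adduct before it equilibrates, should give the (2Z) enoate while the (4E) geometry of the aldehyde is carried through.

Step 2
Reactants: 3 methyl (2Z,4E)-4-methylhexa-2,4-dienoate
Product: 4 (2Z,4E)-4-methylhexa-2,4-dien-1-ol
Conditions: i-Bu2AlH (2.2 equiv), CH2Cl2, −78 °C; aq. potassium sodium tartrate
Reagents that add atoms: none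
Why: 1,2-reduction of the ester by the aluminium hydride at low temperature should reach the allylic alcohol without touching either alkene geometry.

Step 3
Reactants: 4 (2Z,4E)-4-methylhexa-2,4-dien-1-ol
Product: 5 tert-butyldimethylsilyl ether of 4
Conditions: TBSCl, imidazole, CH2Cl2, 0 °C to rt
Reagents that add atoms: tert-butyldimethylsilyl chloride, CC(C)(C)[Si](C)(C)Cl
Why: standard silylation of a primary alcohol, needed so that the alcohol cannot enter the ketal of the quinone monoketal in step 4 and tether the cycloaddition in the wrong stereochemical sense.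

Step 4
Reactants: 6 2-methoxy-6-methylphenol; 5 tert-butyldimethylsilyl ether of 4 (3 equiv, excess recovered)
Product: 8 racemic bicyclo[2.2.2]octenone adduct (C7 ketone and C8 dimethyl ketal; C1 CH2OTBS and C2 butenyl cis and syn to the C4=C4a bridge), via masked o-benzoquinone 7 (not isolated)
Conditions: PhI(OAc)2 (1.2 equiv), MeOH, slow addition of 6 to oxidant and 5, rt to 40 °C
Reagents that add atoms: methanol, CO
Why: oxidative dearomatisation in methanol gives the electron-poor diene 7, which is trapped in an inverse-demand Diels–Alder reaction by the (Z)-disubstituted alkene of 5 (a (Z)-diene cannot reach the s-cis form and so serves only as the two-electron partner); the diene terminus next to the ketal carbon (C8a, larger LUMO coefficient) pairs with the CH2OTBS-bearing terminus of the dienyl system (C1, larger HOMO coefficient), so the butenyl-bearing C2 joins the methyl-bearing C3, and endo addition places both cis substituents syn to the new C4=C4a bridge, which sets C1, C2, C3 and C8a in their relative sense.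

Step 5
Reactants: 8 racemic bicyclo[2.2.2]octenone adduct
Product: 9 single enantiomer of the adduct (configuration as in the SMILES)
Conditions: preparative supercritical-fluid chromatography, amylose tris(3,5-dimethylphenylcarbamate) on silica, CO2/MeOH
Reagents that add atoms: none
Why: direct chromatographic resolution of enantiomers on a polysaccharide carbamate phase, for which a rigid bicycle with ketone, ketal and ether acceptor sites is a favourable case, with no bond made or broken.

Step 6
Reactants: 9 single enantiomer of the adduct
Product: 11 bicyclic C7 ketone with C8 as CH2, via C8-monomethoxy ketone 10 (not isolated)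
Conditions: SmI2 (5 equiv), THF/MeOH, rt
Reagents that add atoms: none
Why: reductive deketalisation, in which SmI2 forms the ketyl, transfers a second electron and expels methoxide from the carbon alpha to the ketone, should run twice in succession through 10 and leave the isolated alkenes, the silyl ether and the four stereocentres alone.

Step 7
Reactants: 11 bicyclic C7 ketone; 12 vinylmagnesium bromide
Product: 13 vinyl carbinol (vinyl on C7 syn to the C4=C4a bridge, hydroxyl toward the C1–C2 bridge)
Conditions: CeCl3 (anhydrous), CH2=CHMgBr, THF, −78 °C; aq. NH4Cl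
Reagents that add atoms: none
Why: 1,2-addition of the weakly basic organocerium reagent avoids enolisation toward C8, and the reagent should enter from the sector between the C7–C8 and C4=C4a bridges, where only in-plane vinylic hydrogens lie, and not from the sector into which H1 and H2 point, which sets the C7 carbinol centre with the vinyl group syn to the C4=C4a bridge.

Step 8
Reactants: 13 vinyl carbinol
Product: 16 trimethylsilyl enol ether (C6=C7) of the cis-fused C7 ketone, via potassium alkoxide 14 (not isolated), via potassium enolate 15 (not isolated)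
Conditions: KH (3 equiv), 18-crown-6, THF, 0 °C to rt; then TMSCl/Et3N, −78 °C
Reagents that add atoms: chlorotrimethylsilane, C[Si](C)(C)Cl
Why: KH converts 13 into alkoxide 14, and with the potassium ion held by 18-crown-6 the oxyanion weakens the C3–C7 bond so that the 1,5-diene C5=C6–C7–C3–C4=C4a undergoes a concerted suprafacial [3,3] shift (anionic oxy-Cope rearrangement) through the boat array that the bicycle enforces, forming C4a–C5, breaking C3–C7 and leaving enolate 15. The closest known reaction type is the alkoxide-accelerated rearrangement of 2-vinylbicyclo[2.2.2]oct-5-en-2-ols to cis-fused octalones. Ring B (C4a–C5–C6–C7–C8–C8a) closes as a six-membered ring by the sigmatropic C5–C4a bond formation itself, and ring A (C1–C2–C3=C4–C4a–C8a) is the cyclohexene set free when the C3–C7 bridge bond opens. The one new stereocentre, C4a, is fixed by the bicycle: C5 can reach C4a only on the face of the C4=C4a bond turned toward the C7–C8 bridge, the side on which C8 already hangs from C8a, so H4a and H8a come out cis, while C1, C2 and C8a are not touched. The step needs the vinyl group syn to the C4=C4a bridge (set in step 7) and it needs the C6=C7 position of the enolate to survive, which is secured by silylating 15 on oxygen at −78 °C before any proton source is admitted, giving 16 as the protected form of the C7 ketone.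

Step 9
Reactants: 16 trimethylsilyl enol ether
Product: 17 cis-fused C5=C6 enone (C7 ketone)
Conditions: Pd(OAc)2 (1.05 equiv), MeCN, rt
Reagents that add atoms: none
Why: Saegusa–Ito oxidation, in which the silyl enol ether gives an oxa-π-allyl palladium species that loses a beta-hydrogen from C5, can form only the C5=C6 enone because C7 bears no hydrogen, and the trisubstituted alkenes are poor ligands for the palladium salt at room temperature.

Step 10
Reactants: 17 cis-fused C5=C6 enone
Product: 19 8-methyl enone (methyl on the face of H8a), via lithium dienolate 18 (not isolated)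
Conditions: LiN(i-Pr)2 (1.1 equiv), THF, −78 °C; MeI, DMPU, −78 to −30 °C
Reagents that add atoms: iodomethane, CI
Why: kinetic deprotonation of the enone takes the alpha-prime hydrogen at C8 (cross-conjugated dienolate 18), and C-alkylation should occur on the convex face of the cis-fused bicycle, syn to H8a and anti to the C8a–C1 bond, because ring A covers the other face, which sets C8.

Step 11
Reactants: 19 8-methyl enone
Product: 20 8-methyl C7 ketone (C5–C6 saturated)
Conditions: H2 (1 atm), RhCl(PPh3)3 (10 mol%), benzene, rt
Reagents that add atoms: none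
Why: homogeneous hydrogenation with this rhodium complex reduces the cis-disubstituted C5=C6 bond of the enone and is known to spare trisubstituted alkenes (C3=C4 and the butenyl group) and ketones, and no stereocentre is formed.

Step 12
Reactants: 20 8-methyl C7 ketone
Product: 21 C7 alcohol (hydroxyl cis to the C8 methyl, both on the face of H4a and H8a)
Conditions: LiBH(s-Bu)3 (1.5 equiv), THF, −78 °C; then H2O2, aq. NaOH, 0 °C
Reagents that add atoms: none
Why: reduction of a 2-alkylcyclohexanone by the bulky borohydride proceeds by equatorial attack on the chair that holds the C8 methyl equatorial (the axial path is blocked by the syn-axial H5 and H8a), which should give the axial C7 alcohol cis to the methyl, as in the formation of cis-2-methylcyclohexanol.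

Step 13
Reactants: 21 C7 alcohol
Product: 22 diol (C1 CH2OH, C7 OH)
Conditions: Bu4NF, THF, 0 °C to rt
Reagents that add atoms: none
Why: fluoride cleavage of the silyl ether is driven by the Si–F bond, and nothing else in 21 responds to the reagent.

Step 14
Reactants: 22 diol
Product: 23 C1 aldehyde with free C7 hydroxyl
Conditions: TEMPO (10 mol%), PhI(OAc)2 (1.1 equiv), CH2Cl2, rt
Reagents that add atoms: none
Why: oxoammonium oxidation is selective for primary over secondary alcohols, the more so as the C7 hydroxyl is axial and flanked by the C8 methyl; the mildly acidic medium should not epimerise C1, and no lactol can form because the C7 oxygen and C1 lie on opposite faces of ring B.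

Step 15
Reactants: 23 C1 aldehyde; 24 triethyl (E)-4-phosphonocrotonate
Product: 25 ethyl (2E,4E)-dienoate with free C7 hydroxyl
Conditions: LiN(SiMe3)2, THF, −78 °C; then 23, −78 to 0 °C
Reagents that add atoms: none
Why: Horner–Wadsworth–Emmons olefination with the vinylogous phosphonate reacting at the carbon next to phosphorus should form the new double bond trans and keep the existing one, and the stabilised anion at low temperature is too weak a base to epimerise C1 or to be quenched by the C7 alcohol.

Step 16
Reactants: 25 ethyl (2E,4E)-dienoate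
Product: 26 pyridinium salt of the C7 sulfate monoester
Conditions: SO3·pyridine (5 equiv), pyridine, rt to 40 °C
Reagents that add atoms: sulfur trioxide pyridine complex, O=S(=O)([O-])[n+]1ccccc1
Why: O-sulfation of a secondary alcohol by transfer of SO3 from the amine complex occurs at oxygen with retention at C7 and does not touch the alkenes or the dienoate.

Step 17
Reactants: 26 pyridinium salt of the C7 sulfate monoester
Product: 28 target CNP0450810.2, via dilithium salt 27 (not isolated)
Conditions: LiOH, THF/MeOH/H2O, rt; then 1 M HCl to pH 1, 0 °C, C18 desalting, lyophilisation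
Reagents that add atoms: lithium hydroxide, [Li+].[OH-]
Why: saponification of the ethyl ester by hydroxide leaves the sulfate monoester anion intact, and cold strong acid followed by reversed-phase desalting then protonates both anionic sites to give the diacid form.

**Compound list**

1 | tiglic aldehyde, (E)-2-methylbut-2-enal | C/C=C(\C)C=O | starting material
2 | methyl bis(2,2,2-trifluoroethyl)phosphonoacetate | COC(=O)CP(=O)(OCC(F)(F)F)OCC(F)(F)F | starting material
3 | methyl (2Z,4E)-4-methylhexa-2,4-dienoate | C/C=C(\C)/C=C\C(=O)OC | intermediate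
4 | (2Z,4E)-4-methylhexa-2,4-dien-1-ol | C/C=C(\C)/C=C\CO | intermediate
5 | tert-butyldimethylsilyl ether of 4 | C/C=C(\C)/C=C\CO[Si](C)(C)C(C)(C)C | intermediate
6 | 2-methoxy-6-methylphenol | COc1cccc(C)c1O | starting material
7 | 6,6-dimethoxy-2-methylcyclohexa-2,4-dien-1-one (masked o-benzoquinone) | COC1(OC)C=CC=C(C)C1=O | intermediate (not isolated)
8 | racemic Diels–Alder adduct: bicyclo[2.2.2]octene with bridgeheads C3 (methyl) and C8a (H), bridges C4=C4a, C7(=O)–C8(OMe)2 and C2–C1; C2 butenyl and C1 CH2OTBS cis, both syn to the C4=C4a bridge | C/C=C(\C)[C@@H]1[C@]2(C)C=C[C@@H](C(OC)(OC)C2=O)[C@@H]1CO[Si](C)(C)C(C)(C)C.C/C=C(\C)[C@H]1[C@@]2(C)C=C[C@H](C(OC)(OC)C2=O)[C@H]1CO[Si](C)(C)C(C)(C)C | intermediate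
9 | resolved adduct, the enantiomer carried forward | C/C=C(\C)[C@@H]1[C@]2(C)C=C[C@@H](C(OC)(OC)C2=O)[C@@H]1CO[Si](C)(C)C(C)(C)C | intermediate
10 | C8-monomethoxy ketone (C8 configuration open) | C/C=C(\C)[C@@H]1[C@]2(C)C=C[C@@H](C(OC)C2=O)[C@@H]1CO[Si](C)(C)C(C)(C)C | intermediate (not isolated)
11 | bicyclic C7 ketone, C8 as CH2, other features as in 9 | C/C=C(\C)[C@@H]1[C@]2(C)C=C[C@@H](CC2=O)[C@@H]1CO[Si](C)(C)C(C)(C)C | intermediate
12 | vinylmagnesium bromide | C=C[Mg]Br | starting material
13 | vinyl carbinol: C7 bears vinyl (syn to the C4=C4a bridge) and hydroxyl (toward the C1–C2 bridge) | C/C=C(\C)[C@@H]1[C@]2(C)C=C[C@@H](C[C@@]2(O)C=C)[C@@H]1CO[Si](C)(C)C(C)(C)C | intermediate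
14 | potassium alkoxide of 13 | C/C=C(\C)[C@@H]1[C@]2(C)C=C[C@@H](C[C@@]2([O-])C=C)[C@@H]1CO[Si](C)(C)C(C)(C)C.[K+] | intermediate (not isolated)
15 | potassium C6=C7 enolate of the cis-fused C7 ketone (H4a and H8a cis; C1 CH2OTBS and C2 butenyl on the face of H8a) | C/C=C(\C)[C@@H]1C(C)=C[C@H]2CC=C([O-])C[C@H]2[C@@H]1CO[Si](C)(C)C(C)(C)C.[K+] | intermediate (not isolated)
16 | trimethylsilyl enol ether (C6=C7–OTMS) of the cis-fused C7 ketone | C/C=C(\C)[C@@H]1C(C)=C[C@H]2CC=C(O[Si](C)(C)C)C[C@H]2[C@@H]1CO[Si](C)(C)C(C)(C)C | intermediate
17 | cis-fused enone, C5=C6–C7=O | C/C=C(\C)[C@@H]1C(C)=C[C@H]2C=CC(=O)C[C@H]2[C@@H]1CO[Si](C)(C)C(C)(C)C | intermediate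
18 | lithium cross-conjugated dienolate (C5=C6, C7=C8) | C/C=C(\C)[C@@H]1C(C)=C[C@H]2C=CC([O-])=C[C@H]2[C@@H]1CO[Si](C)(C)C(C)(C)C.[Li+] | intermediate (not isolated)
19 | 8-methyl enone, methyl cis to H8a | C/C=C(\C)[C@@H]1C(C)=C[C@H]2C=CC(=O)[C@H](C)[C@H]2[C@@H]1CO[Si](C)(C)C(C)(C)C | intermediate
20 | 8-methyl C7 ketone, ring B saturated | C/C=C(\C)[C@@H]1C(C)=C[C@H]2CCC(=O)[C@H](C)[C@H]2[C@@H]1CO[Si](C)(C)C(C)(C)C | intermediate
21 | C7 alcohol; C1 side chain, C2 butenyl, H4a, H8a, C7 OH and C8 methyl all on one face | C/C=C(\C)[C@@H]1C(C)=C[C@H]2CC[C@H](O)[C@H](C)[C@H]2[C@@H]1CO[Si](C)(C)C(C)(C)C | intermediate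
22 | diol (C1 CH2OH, C7 OH) | C/C=C(\C)[C@@H]1C(C)=C[C@H]2CC[C@H](O)[C@H](C)[C@H]2[C@@H]1CO | intermediate
23 | C1 aldehyde with C7 hydroxyl | C/C=C(\C)[C@@H]1C(C)=C[C@H]2CC[C@H](O)[C@H](C)[C@H]2[C@@H]1C=O | intermediate
24 | triethyl (E)-4-phosphonocrotonate | CCOC(=O)/C=C/CP(=O)(OCC)OCC | starting material
25 | ethyl (2E,4E)-5-(decalinyl)penta-2,4-dienoate with C7 hydroxyl | C/C=C(\C)[C@@H]1C(C)=C[C@H]2CC[C@H](O)[C@H](C)[C@H]2[C@@H]1/C=C/C=C/C(=O)OCC | intermediate
26 | pyridinium salt of the C7 sulfate monoester of 25 | C/C=C(\C)[C@@H]1C(C)=C[C@H]2CC[C@H](OS(=O)(=O)[O-])[C@H](C)[C@H]2[C@@H]1/C=C/C=C/C(=O)OCC.c1cc[nH+]cc1 | intermediate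
27 | dilithium sulfate carboxylate | C/C=C(\C)[C@@H]1C(C)=C[C@H]2CC[C@H](OS(=O)(=O)[O-])[C@H](C)[C@H]2[C@@H]1/C=C/C=C/C(=O)[O-].[Li+].[Li+] | intermediate (not isolated)
28 | CNP0450810.2 | C/C=C(\C)[C@@H]1C(C)=C[C@H]2CC[C@H](OS(=O)(=O)O)[C@H](C)[C@H]2[C@@H]1/C=C/C=C/C(=O)O | target

**Step count and risks**

Total step count: 17. Longest linear sequence: 17 steps (steps 1 to 17 from tiglic aldehyde 1; 6, 12 and 24 enter as purchased materials).

Steps most likely to fail:

Step 4. The transient quinone monoketal may dimerise faster than it adds to a hindered (Z)-disubstituted alkene, and regiocontrol may erode because the quaternary C3–C2 bond has to form. The fallback is a bromine detour that removes the dimerisation pathway. It sets out from 6, which is brominated para to the hydroxyl (N-bromosuccinimide, MeCN, 0 °C) to 4-bromo-2-methoxy-6-methylphenol F1. Oxidation (PhI(OAc)2, MeOH) gives 4-bromo-6,6-dimethoxy-2-methylcyclohexa-2,4-dien-1-one F2, a bromo quinone monoketal that resists dimerisation and can be formed completely before it is heated with 5. The cycloaddition then gives the racemic C4a-bromo adduct F3, and radical hydrodebromination of the vinyl bromide (Bu3SnH, AIBN, benzene, 80 °C) returns to the route at 8.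

Step 8. The alkoxide may cleave heterolytically at C3–C7 to an allyl anion and vinyl ketone pair that recombines in the 1,3 sense or is quenched, and proton transfer to enolate 15 before silylation may scramble the C6=C7 regiochemistry. The fallback is the neutral siloxy-Cope rearrangement. It sets out from 13, which is silylated at the tertiary hydroxyl (N-(trimethylsilyl)imidazole, CH2Cl2, rt) to the trimethylsilyl ether of 13 F4. Thermolysis in degassed o-dichlorobenzene at about 200 °C in base-washed glass should deliver the silyl enol ether as the direct [3,3] product with no basic species present, returning to the route at 16.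

Step 12. Hydride may be delivered to the wrong face of the C7 ketone (axial attack, or reaction through the chair with an axial C8 methyl), giving the C7 epimer. The fallback inverts the carbinol instead of selecting the face. It sets out from 20, which is reduced with a small hydride (NaBH4, MeOH, −20 °C) to the C7 epimer of 21 F5. Mitsunobu reaction (4-nitrobenzoic acid, PPh3, diisopropyl azodicarboxylate, toluene) gives with inversion the 4-nitrobenzoate of 21 F6, and methanolysis (K2CO3, MeOH) returns to the route at 21.

Further compounds
F1 | step 4 | 4-bromo-2-methoxy-6-methylphenol | COc1cc(Br)cc(C)c1O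
F2 | step 4 | 4-bromo-6,6-dimethoxy-2-methylcyclohexa-2,4-dien-1-one | COC1(OC)C=C(Br)C=C(C)C1=O
F3 | step 4 | racemic C4a-bromo analogue of adduct 8 | C/C=C(\C)[C@@H]1[C@]2(C)C=C(Br)[C@@H](C(OC)(OC)C2=O)[C@@H]1CO[Si](C)(C)C(C)(C)C.C/C=C(\C)[C@H]1[C@@]2(C)C=C(Br)[C@H](C(OC)(OC)C2=O)[C@H]1CO[Si](C)(C)C(C)(C)C
F4 | step 8 | trimethylsilyl ether of 13 | C/C=C(\C)[C@@H]1[C@]2(C)C=C[C@@H](C[C@@]2(O[Si](C)(C)C)C=C)[C@@H]1CO[Si](C)(C)C(C)(C)C
F5 | step 12 | C7 epimer of 21 | C/C=C(\C)[C@@H]1C(C)=C[C@H]2CC[C@@H](O)[C@H](C)[C@H]2[C@@H]1CO[Si](C)(C)C(C)(C)C
F6 | step 12 | 4-nitrobenzoate of 21 | C/C=C(\C)[C@@H]1C(C)=C[C@H]2CC[C@H](OC(=O)c3ccc(cc3)[N+](=O)[O-])[C@H](C)[C@H]2[C@@H]1CO[Si](C)(C)C(C)(C)C
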